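In north-west the starting material opens slowly, with a half-life of 19.3 s against 2.0 s for the open intermediate under first nucleophile as charged, so the opening is the rate-limiting step and the yield depends on which nucleophile captures.

    starting material → open intermediate (k1 = 0.036 /s)
    first nucleophile + open intermediate → target (k2 = 17 /M/s)
    second nucleophile + open intermediate → other capture product (k3 = 8.2 /M/s)
    2 first nucleophile → homo dimer (k4 = 2.7 /M/s)
    second nucleophile + target ⇌ idle adduct, settled at all times (K5 = 24 /M)
    open intermediate + capture agent → trapped intermediate (k6 = 0.98 /M/s)

| setting | east | west | north-west |
|---|---|---|---|
| starting material | 10 mM (fed, over 1.5 min) | 10 mM | 10 mM |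
| first nucleophile | 20.0 mM | 20.0 mM (fed, over 1.5 min) | 20.0 mM |
| second nucleophile | 30.0 mM | 30.0 mM | 30.0 mM |
| capture agent | 1.00 mM | 1.00 mM | 1.00 mM |
| time | 2.0 min | 2.0 min | 2.0 min |
| remark | all else is in the flask from the start; the feed brings no volume worth counting | all else is in the flask from the start; the feed brings no volume worth counting | everything together at the start |

- the flask that comes out highest in amount of target, in percent of the starting material charged, or "all alike" when all lie within 1.5 percentage points (east / west / north-west / all alike)
- target at the end, in percent of the starting material charged, east
- target at the end, in percent of the starting material charged, west
- target at the end, in percent of the starting material charged, north-west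

- amounts and yields of target count idle adduct too
- for a step with 2 of a species take k times the square, and two of it per event
- run time (east): 2.0 min

The quick number comes from one freeze. Capture can take at most 10 mM of second nucleophile, a third of its charge, so [second nucleophile] is held at 30.0 mM and its capture becomes pseudo-first-order. The open intermediate then splits evenly when [first nucleophile] equals the even-split level, the capture constant of second nucleophile over that of first nucleophile, times [second nucleophile]: 14.5 mM.

Meanwhile first nucleophile dimerises with a first half-life of 9.26 s, shorter than 19.3 s, so its level falls while the material opens. The split is read at the moment half the starting material has opened. In north-west, [first nucleophile] is then 6.49 mM, below the even-split level, which gives target a share of 31.0%. In east, the feed delays that moment by 45.0 s, to 64.3 s; [first nucleophile] is 2.52 mM and the share 14.8%. The reckoning stops at west, where the feed shapes the level.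

The forecast, the hunch that came with the request, gives 18% for east, 19% for west and 27% for north-west: “All-at-once addition best matches the early burst of intermediate to the early high nucleophile level”. The reckoning stands above it for north-west and below it for east.

| Flask | Forecast | Simulation |
|---|---|---|
| east | 18% | 13.9% |
| west | 19% | 21.7% |
| north-west | 27% | 29.5% |

The forecast's north-west stands; its north-west figure of 27% would be put in question by less second nucleophile, as in the neighbour of north-west with 7.5 mM, where the run gives 54.2%, twice that figure. In the neighbour of north-west with 51 mM of second nucleophile, the even-split level becomes 24.7 mM, the share 20.8%, and the run gives 20.9%. North-west has nearly come to rest: with 1.33% starting material left at 2.00 min, it goes from 29.5% to 29.6% by 20.0 min. East has not, holding 10.1% starting material and 2.17% open intermediate at 2.00 min, and it climbs from 13.9% to 14.8% by 20.0 min.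

The numbers were set for the occasion; what happens was integrated by code.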